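**Retrosynthetic overview** (germacrane numbering, defined in the assumption line)
1. The lactone C6–O bond is the key disconnection: the carboxyl oxygen of a cyclodeca-2,7-dienyl acrylate is added across the ring C5=C6 olefin (sets C6); desilylation then gives the target.
2. The ten-membered carbocycle comes from ring-closing metathesis at C5=C6 of an acyclic tetraene that already carries the C8 angelate.
3. The C7–C8 bond and both stereocentres come from an enantioselective chromium-catalysed 2-(alkoxycarbonyl)pentadienylation of a C8 aldehyde, followed by angeloylation.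
4. The C1=C10 enoate comes from a Horner–Wadsworth–Emmons olefination; the C4 stereocentre from a copper-catalysed asymmetric allylic alkylation of methyl 4-bromocrotonate.
5. Ring order: carbocycle first (metathesis), lactone second (C–O bond formation).

Assumption: positions are labelled C1=C10 (ring enoate, C14 = CO2Me on C10), C4 (bears C15H2OH), C6 (lactone O-carbon), C7, C8 (angelate carbon), C11=C13 (exo-methylene), C12 (lactone C=O). The target is read as (3aS,4R,6E,10R,11aR) with a (Z)-2-methylbut-2-enoate. For each chiral ligand the antipode that gives the stated configuration is taken; the sense of induction is not known for these exact substrates and is to be confirmed on the first product.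

**Route**

Step 1
Reactants: 1 methyl (2E)-4-bromobut-2-enoate; 2 [2-(1,3-dioxan-2-yl)ethyl]magnesium bromide (0.5 M in THF)
Product: 3 methyl (2R)-2-[2-(1,3-dioxan-2-yl)ethyl]but-3-enoate
Conditions: CuBr·SMe2 (2 mol %), (S,S)-Taniaphos [1-[α-(dimethylamino)-2-(diphenylphosphino)benzyl]-2-(diphenylphosphino)ferrocene, C43H39FeNP2] (2.4 mol %), CH2Cl2, −78 °C, slow addition of 2
Reagents that add atoms: none
Why: Copper-catalysed asymmetric allylic alkylation (SN2′) of a 4-halocrotonate with a Grignard reagent; the chiral copper–diphosphine complex delivers the alkyl group to the carbon next to the ester and sets C4 as R.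

Step 2
Reactants: 3 methyl (2R)-2-[2-(1,3-dioxan-2-yl)ethyl]but-3-enoate
Product: 4 (2R)-2-[2-(1,3-dioxan-2-yl)ethyl]but-3-en-1-ol
Conditions: LiAlH4, Et2O, −20 → 0 °C
Reagents that add atoms: none
Why: Hydride reduction of the ester to the primary alcohol (C15); the acetal and vinyl group are inert and the stereocentre is not enolised at low temperature.

Step 3
Reactants: 4 (2R)-2-[2-(1,3-dioxan-2-yl)ethyl]but-3-en-1-ol
Product: 5 tert-butyl{[(2R)-2-[2-(1,3-dioxan-2-yl)ethyl]but-3-en-1-yl]oxy}diphenylsilane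
Conditions: TBDPSCl, imidazole, CH2Cl2, rt
Reagents that add atoms: tert-butyl(chloro)diphenylsilane (TBDPSCl), CC(C)(C)[Si](Cl)(c1ccccc1)c1ccccc1
Why: Standard silylation of a primary alcohol; this silyl ether tolerates the later aqueous and anhydrous acid steps.

Step 4
Reactants: 5 tert-butyl{[(2R)-2-[2-(1,3-dioxan-2-yl)ethyl]but-3-en-1-yl]oxy}diphenylsilane
Product: 6 (4R)-4-{[(tert-butyldiphenylsilyl)oxy]methyl}hex-5-enal
Conditions: AcOH/H2O/THF (3:1:1), 55 °C
Reagents that add atoms: water, O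
Why: Acid hydrolysis of the cyclic acetal frees the C1 aldehyde; the tert-butyldiphenylsilyl ether is stable to aqueous acetic acid.

Step 5
Reactants: 7 methyl 2-(diethoxyphosphoryl)acetate; 8 2-bromo-1,1-dimethoxyethane
Product: 9 methyl 2-(diethoxyphosphoryl)-4,4-dimethoxybutanoate (racemic)
Conditions: NaH, NaI (10 mol %), DMF, 70 °C
Reagents that add atoms: none
Why: C-alkylation of the phosphonoacetate anion (iodide-assisted SN2) installs C9 and the masked C8 aldehyde.

Step 6
Reactants: 9 methyl 2-(diethoxyphosphoryl)-4,4-dimethoxybutanoate; 6 (4R)-4-{[(tert-butyldiphenylsilyl)oxy]methyl}hex-5-enal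
Product: 10 methyl (2E,6R)-6-{[(tert-butyldiphenylsilyl)oxy]methyl}-2-(2,2-dimethoxyethyl)octa-2,7-dienoate
Conditions: NaH, THF, 0 °C → rt; chromatographic removal of the minor (2Z) isomer
Reagents that add atoms: none
Why: Horner–Wadsworth–Emmons olefination with an α-substituted phosphonoacetate gives mainly the enoate with the chain trans to CO2Me, which is the C1=C10 geometry of the target.

Step 7
Reactants: 10 methyl (2E,6R)-6-{[(tert-butyldiphenylsilyl)oxy]methyl}-2-(2,2-dimethoxyethyl)octa-2,7-dienoate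
Product: 11 methyl (2E,6R)-6-{[(tert-butyldiphenylsilyl)oxy]methyl}-2-(2-oxoethyl)octa-2,7-dienoate
Conditions: CF3CO2H/H2O (1:1), CHCl3, 0 °C; used crude at once
Reagents that add atoms: water, O
Why: Mild acetal hydrolysis at 0 °C frees the C8 aldehyde; the β,γ-unsaturated aldehyde is not purified, to avoid isomerisation into conjugation.

Step 8
Reactants: 12 acrolein; 13 tert-butyl acrylate
Product: 14 tert-butyl 3-hydroxy-2-methylidenepent-4-enoate (racemic)
Conditions: 1,4-diazabicyclo[2.2.2]octane (DABCO, 20 mol %), 1,4-dioxane/H2O (1:1), 0 °C → rt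
Reagents that add atoms: none
Why: Morita–Baylis–Hillman reaction; the stereocentre is removed in the next step.

Step 9
Reactants: 14 tert-butyl 3-hydroxy-2-methylidenepent-4-enoate
Product: 15 tert-butyl (2Z)-2-(bromomethyl)penta-2,4-dienoate
Conditions: N-bromosuccinimide, Me2S, CH2Cl2, 0 °C → rt
Reagents that add atoms: N-bromosuccinimide, O=C1CCC(=O)N1Br
Why: Corey–Kim-type activation of the Baylis–Hillman alcohol and SN2′ attack of bromide at the acrylate CH2 give the conjugated bromide with the vinyl group trans to the ester, under neutral conditions that spare the tert-butyl ester.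

Step 10
Reactants: 11 methyl (2E,6R)-6-{[(tert-butyldiphenylsilyl)oxy]methyl}-2-(2-oxoethyl)octa-2,7-dienoate; 15 tert-butyl (2Z)-2-(bromomethyl)penta-2,4-dienoate
Product: 17 tert-butyl (3R,4R,6E,10R)-10-{[(tert-butyldiphenylsilyl)oxy]methyl}-3-ethenyl-4-hydroxy-6-(methoxycarbonyl)-2-methylidenedodeca-6,11-dienoate, via trimethylsilyl ether 16 (not isolated)
Conditions: CrCl2 (10 mol %), (S,S)-1,8-bis(4-isopropyl-4,5-dihydrooxazol-2-yl)-3,6-diphenyl-9H-carbazole (12 mol %), i-Pr2NEt (30 mol %), Mn powder (3 equiv), Me3SiCl (2 equiv), THF, 0 °C; then 1 M HCl, THF, 0 °C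
Reagents that add atoms: none
Why: Catalytic asymmetric Nozaki–Hiyama–Kishi 2-(alkoxycarbonyl)allylation: the trivalent allylchromium adds through C7 in a closed chair transition state with the vinyl group cis to CH2Cr, which gives the syn C7/C8 adduct; the carbazole bis(oxazoline) ligand selects the aldehyde face (C8 R), and the tert-butyl ester prevents lactonisation onto C8–OH.

Step 11
Reactants: 17 tert-butyl (3R,4R,6E,10R)-10-{[(tert-butyldiphenylsilyl)oxy]methyl}-3-ethenyl-4-hydroxy-6-(methoxycarbonyl)-2-methylidenedodeca-6,11-dienoate; 18 angelic acid [(2Z)-2-methylbut-2-enoic acid]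
Product: 20 tert-butyl (3R,4R,6E,10R)-10-{[(tert-butyldiphenylsilyl)oxy]methyl}-3-ethenyl-6-(methoxycarbonyl)-4-{[(2Z)-2-methylbut-2-enoyl]oxy}-2-methylidenedodeca-6,11-dienoate, via mixed anhydride 19 (not isolated)
Conditions: 18, 2,4,6-trichlorobenzoyl chloride, Et3N, toluene, rt; then 17, 75 °C (no DMAP)
Reagents that add atoms: none
Why: Yamaguchi mixed-anhydride esterification without a nucleophilic catalyst acylates the hindered C8 hydroxyl with retention and keeps the (Z) geometry of the angelate.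

Step 12
Reactants: 20 tert-butyl (3R,4R,6E,10R)-10-{[(tert-butyldiphenylsilyl)oxy]methyl}-3-ethenyl-6-(methoxycarbonyl)-4-{[(2Z)-2-methylbut-2-enoyl]oxy}-2-methylidenedodeca-6,11-dienoate
Product: 21 tert-butyl 2-[(1R,2Z,4R,7E,10R)-4-{[(tert-butyldiphenylsilyl)oxy]methyl}-8-(methoxycarbonyl)-10-{[(2Z)-2-methylbut-2-enoyl]oxy}cyclodeca-2,7-dien-1-yl]prop-2-enoate
Conditions: second-generation Grubbs catalyst (H2IMes)(PCy3)Cl2Ru=CHPh (10 mol %), 1,4-benzoquinone (20 mol %), CH2Cl2 (1 mM), 40 °C
Reagents that add atoms: none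
Why: Ring-closing metathesis of the two monosubstituted vinyl groups; the ring-cis enoate acts as a turn element, the product is a nearly strain-free cis,cis-cyclodeca-1,6-diene, and the acrylate, ring enoate and angelate olefins are too hindered or electron-poor to take part.

Step 13
Reactants: 21 tert-butyl 2-[(1R,2Z,4R,7E,10R)-4-{[(tert-butyldiphenylsilyl)oxy]methyl}-8-(methoxycarbonyl)-10-{[(2Z)-2-methylbut-2-enoyl]oxy}cyclodeca-2,7-dien-1-yl]prop-2-enoate
Product: 23 methyl (3aS,4R,6E,10R,11aR)-10-{[(tert-butyldiphenylsilyl)oxy]methyl}-3-methylidene-4-{[(2Z)-2-methylbut-2-enoyl]oxy}-2-oxo-2,3,3a,4,5,8,9,10,11,11a-decahydrocyclodeca[b]furan-6-carboxylate, via carboxylic acid 22 (not isolated)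
Conditions: HN(SO2CF3)2 (10 mol %), (CF3)2CHOH/CH2Cl2 (1:3), 0 → 35 °C
Reagents that add atoms: none
Why: Proposed new method: one-flask dealkylative hydrolactonization of a tert-butyl 2-(cycloalk-2-enyl)acrylate, in which the strong acid first releases isobutene to give acid 22 and then, in the hydrogen-bonding fluoroalcohol, protonates C5 of the only electron-rich olefin while the carboxyl C=O closes 5-exo on C6 in an asynchronous concerted addition (no free cation, so no hydride shift to C4); allylic 1,3-strain keeps H7 in the olefin plane so the carboxyl reaches only one face and the trans-fused lactone (C6 R) results; the closest known reactions are Brønsted- or Lewis-acid-catalysed hydroacyloxylation of unactivated alkenes with free acids in fluoroalcohols and iodolactonisation of tert-butyl esters, neither shown on a medium-ring cis-olefin with an α-methylene acid or ester.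

Step 14
Reactants: 23 methyl (3aS,4R,6E,10R,11aR)-10-{[(tert-butyldiphenylsilyl)oxy]methyl}-3-methylidene-4-{[(2Z)-2-methylbut-2-enoyl]oxy}-2-oxo-2,3,3a,4,5,8,9,10,11,11a-decahydrocyclodeca[b]furan-6-carboxylate
Product: 24 methyl (3aS,4R,6E,10R,11aR)-10-(hydroxymethyl)-3-methylidene-4-{[(2Z)-2-methylbut-2-enoyl]oxy}-2-oxo-2,3,3a,4,5,8,9,10,11,11a-decahydrocyclodeca[b]furan-6-carboxylate (CNP0167542.1)
Conditions: HF·pyridine, pyridine/THF, 0 °C → rt
Reagents that add atoms: none
Why: Buffered fluoride desilylation frees the C15 hydroxyl without touching the α-methylene lactone, the angelate or the methyl ester.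

**Compound list**

1 | methyl (2E)-4-bromobut-2-enoate | COC(=O)/C=C/CBr | starting material
2 | [2-(1,3-dioxan-2-yl)ethyl]magnesium bromide | Br[Mg]CCC1OCCCO1 | starting material
3 | methyl (2R)-2-[2-(1,3-dioxan-2-yl)ethyl]but-3-enoate | C=C[C@H](C(=O)OC)CCC1OCCCO1 | intermediate
4 | (2R)-2-[2-(1,3-dioxan-2-yl)ethyl]but-3-en-1-ol | C=C[C@H](CO)CCC1OCCCO1 | intermediate
5 | tert-butyl{[(2R)-2-[2-(1,3-dioxan-2-yl)ethyl]but-3-en-1-yl]oxy}diphenylsilane | C=C[C@H](CO[Si](c1ccccc1)(c1ccccc1)C(C)(C)C)CCC2OCCCO2 | intermediate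
6 | (4R)-4-{[(tert-butyldiphenylsilyl)oxy]methyl}hex-5-enal | C=C[C@H](CO[Si](c1ccccc1)(c1ccccc1)C(C)(C)C)CCC=O | intermediate
7 | methyl 2-(diethoxyphosphoryl)acetate | CCOP(=O)(OCC)CC(=O)OC | starting material
8 | 2-bromo-1,1-dimethoxyethane | COC(CBr)OC | starting material
9 | methyl 2-(diethoxyphosphoryl)-4,4-dimethoxybutanoate (racemic) | CCOP(=O)(OCC)C(CC(OC)OC)C(=O)OC | intermediate
10 | methyl (2E,6R)-6-{[(tert-butyldiphenylsilyl)oxy]methyl}-2-(2,2-dimethoxyethyl)octa-2,7-dienoate | C=C[C@H](CO[Si](c1ccccc1)(c1ccccc1)C(C)(C)C)CC/C=C(/C(=O)OC)CC(OC)OC | intermediate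
11 | methyl (2E,6R)-6-{[(tert-butyldiphenylsilyl)oxy]methyl}-2-(2-oxoethyl)octa-2,7-dienoate | C=C[C@H](CO[Si](c1ccccc1)(c1ccccc1)C(C)(C)C)CC/C=C(/C(=O)OC)CC=O | intermediate
12 | acrolein | C=CC=O | starting material
13 | tert-butyl acrylate | C=CC(=O)OC(C)(C)C | starting material
14 | tert-butyl 3-hydroxy-2-methylidenepent-4-enoate (racemic) | C=CC(O)C(=C)C(=O)OC(C)(C)C | intermediate
15 | tert-butyl (2Z)-2-(bromomethyl)penta-2,4-dienoate | C=C/C=C(\CBr)C(=O)OC(C)(C)C | intermediate
16 | trimethylsilyl ether of 17 (C8–OSiMe3) | C=C(C(=O)OC(C)(C)C)[C@@H](C=C)[C@H](O[Si](C)(C)C)C/C(C(=O)OC)=C\CC[C@H](C=C)CO[Si](c1ccccc1)(c1ccccc1)C(C)(C)C | intermediate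
17 | tert-butyl (3R,4R,6E,10R)-10-{[(tert-butyldiphenylsilyl)oxy]methyl}-3-ethenyl-4-hydroxy-6-(methoxycarbonyl)-2-methylidenedodeca-6,11-dienoate | C=C(C(=O)OC(C)(C)C)[C@@H](C=C)[C@H](O)C/C(C(=O)OC)=C\CC[C@H](C=C)CO[Si](c1ccccc1)(c1ccccc1)C(C)(C)C | intermediate
18 | angelic acid, (2Z)-2-methylbut-2-enoic acid | C/C=C(/C)C(=O)O | starting material
19 | (2Z)-2-methylbut-2-enoic 2,4,6-trichlorobenzoic anhydride | C/C=C(/C)C(=O)OC(=O)c1c(Cl)cc(Cl)cc1Cl | intermediate
20 | tert-butyl (3R,4R,6E,10R)-10-{[(tert-butyldiphenylsilyl)oxy]methyl}-3-ethenyl-6-(methoxycarbonyl)-4-{[(2Z)-2-methylbut-2-enoyl]oxy}-2-methylidenedodeca-6,11-dienoate | C=C(C(=O)OC(C)(C)C)[C@@H](C=C)[C@H](OC(=O)/C(C)=C\C)C/C(C(=O)OC)=C\CC[C@H](C=C)CO[Si](c1ccccc1)(c1ccccc1)C(C)(C)C | intermediate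
21 | tert-butyl 2-[(1R,2Z,4R,7E,10R)-4-{[(tert-butyldiphenylsilyl)oxy]methyl}-8-(methoxycarbonyl)-10-{[(2Z)-2-methylbut-2-enoyl]oxy}cyclodeca-2,7-dien-1-yl]prop-2-enoate | C=C(C(=O)OC(C)(C)C)[C@H]1/C=C\[C@H](CO[Si](c2ccccc2)(c2ccccc2)C(C)(C)C)CC/C=C(/C(=O)OC)C[C@H]1OC(=O)/C(C)=C\C | intermediate
22 | 2-[(1R,2Z,4R,7E,10R)-4-{[(tert-butyldiphenylsilyl)oxy]methyl}-8-(methoxycarbonyl)-10-{[(2Z)-2-methylbut-2-enoyl]oxy}cyclodeca-2,7-dien-1-yl]prop-2-enoic acid | C=C(C(=O)O)[C@H]1/C=C\[C@H](CO[Si](c2ccccc2)(c2ccccc2)C(C)(C)C)CC/C=C(/C(=O)OC)C[C@H]1OC(=O)/C(C)=C\C | intermediate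
23 | methyl (3aS,4R,6E,10R,11aR)-10-{[(tert-butyldiphenylsilyl)oxy]methyl}-3-methylidene-4-{[(2Z)-2-methylbut-2-enoyl]oxy}-2-oxo-2,3,3a,4,5,8,9,10,11,11a-decahydrocyclodeca[b]furan-6-carboxylate | C=C1C(=O)O[C@@H]2C[C@H](CO[Si](c3ccccc3)(c3ccccc3)C(C)(C)C)CC/C=C(/C(=O)OC)C[C@@H](OC(=O)/C(C)=C\C)[C@@H]12 | intermediate
24 | methyl (3aS,4R,6E,10R,11aR)-10-(hydroxymethyl)-3-methylidene-4-{[(2Z)-2-methylbut-2-enoyl]oxy}-2-oxo-2,3,3a,4,5,8,9,10,11,11a-decahydrocyclodeca[b]furan-6-carboxylate | C=C1C(=O)O[C@@H]2C[C@H](CO)CC/C=C(/C(=O)OC)C[C@@H](OC(=O)/C(C)=C\C)[C@@H]12 | target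

**Step count**
Total: 14 steps. Longest linear sequence: 11 steps (1, 2, 3, 4, 6, 7, 10, 11, 12, 13, 14).

**Three steps most likely to fail**

Step 13 (proposed new hydrolactonization). Risks: protonation at C6 with a hydride shift from C4, closure at C5 to a bridged δ-lactone, participation of the angelate carbonyl, or early loss of the silyl ether. The fallback uses known chemistry, sets out from 21 and comes back at 23. The tert-butyl ester of 21 is cleaved with CF3CO2H in CH2Cl2 at 0 °C and acid 22 is isolated. Kinetic iodolactonisation (I2, NaHCO3, MeCN, 0 °C; 5-exo, anti addition) gives the 5-iodo trans-fused lactone F1. Radical hydrodeiodination (Bu3SnH, 10 mol % PhSeSePh, Et3B/air, toluene, 0 °C) then gives 23; benzeneselenol formed in the flask is the fast hydrogen donor needed to outrun transannular addition to the enoate.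

Step 12 (ring-closing metathesis). Risks: oligomerisation, or slow initiation at two allylically branched vinyl groups, one of them next to the bulky angelate. The fallback sets out from 17 and comes back at 21. The ring is closed before acylation: metathesis of the free alcohol 17 with the same ruthenium carbene gives the cyclodecadienol F2, in which the C7 vinyl group is less shielded and no ester carbonyl can chelate ruthenium. Yamaguchi angeloylation of F2 (18 through 19, as in step 11) then gives 21.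

Step 10 (asymmetric allylation). Risks: enolisation or isomerisation of the β,γ-unsaturated aldehyde 11 under the chromium conditions, or insufficient enantioselectivity with a dienyl bromide. The fallback sets out from 9 and 15 and comes back at 20; it reverses the order of the two carbon–carbon bond formations so that the allylation is run on a non-isomerisable aldehyde. Acetal 9 is hydrolysed (aqueous CF3CO2H, 0 °C) to methyl 2-(diethoxyphosphoryl)-4-oxobutanoate F3. The same chromium-catalysed allylation with 15 gives the silyl ether F4 and, after acidic work-up, the hydroxy phosphonate F5 (3R,4R; mixture at the phosphonate carbon). Yamaguchi angeloylation gives the angelate phosphonate F6. Horner–Wadsworth–Emmons olefination of F6 with aldehyde 6 (LiCl, 1,8-diazabicyclo[5.4.0]undec-7-ene, MeCN, 0 °C) gives 20.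

**Further compounds**

F1 | step 13 | 5-iodo derivative of 23 (iodine on C5 anti to the lactone oxygen on C6) | C=C1C(=O)O[C@@H]2[C@@H](I)[C@H](CO[Si](c3ccccc3)(c3ccccc3)C(C)(C)C)CC/C=C(/C(=O)OC)C[C@@H](OC(=O)/C(C)=C\C)[C@@H]12
F2 | step 12 | tert-butyl 2-[(1R,2Z,4R,7E,10R)-4-{[(tert-butyldiphenylsilyl)oxy]methyl}-10-hydroxy-8-(methoxycarbonyl)cyclodeca-2,7-dien-1-yl]prop-2-enoate | C=C(C(=O)OC(C)(C)C)[C@H]1/C=C\[C@H](CO[Si](c2ccccc2)(c2ccccc2)C(C)(C)C)CC/C=C(/C(=O)OC)C[C@H]1O
F3 | step 10 | methyl 2-(diethoxyphosphoryl)-4-oxobutanoate (racemic) | CCOP(=O)(OCC)C(CC=O)C(=O)OC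
F4 | step 10 | 1-tert-butyl 6-methyl (3R,4R)-6-(diethoxyphosphoryl)-3-ethenyl-2-methylidene-4-[(trimethylsilyl)oxy]hexanedioate (mixture at C6) | C=C(C(=O)OC(C)(C)C)[C@@H](C=C)[C@H](O[Si](C)(C)C)CC(C(=O)OC)P(=O)(OCC)OCC
F5 | step 10 | 1-tert-butyl 6-methyl (3R,4R)-6-(diethoxyphosphoryl)-3-ethenyl-4-hydroxy-2-methylidenehexanedioate (mixture at C6) | C=C(C(=O)OC(C)(C)C)[C@@H](C=C)[C@H](O)CC(C(=O)OC)P(=O)(OCC)OCC
F6 | step 10 | 1-tert-butyl 6-methyl (3R,4R)-6-(diethoxyphosphoryl)-3-ethenyl-4-{[(2Z)-2-methylbut-2-enoyl]oxy}-2-methylidenehexanedioate (mixture at C6) | C=C(C(=O)OC(C)(C)C)[C@@H](C=C)[C@H](OC(=O)/C(C)=C\C)CC(C(=O)OC)P(=O)(OCC)OCC
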